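**Retrosynthetic overview**
- The substituted 2-aminoimidazole (ImB) is carried as an imidazo[1,2-a]pyrimidine and unmasked last with hydrazine. The other 2-aminoimidazole (ImA) comes from an α-amino aldehyde plus cyanamide, so the serine-derived stereocentre that controlled C* ends as aromatic C4 of ImA.
- Both dibromopyrrole amides come from one double acylation of a diamine. That diamine comes from one double reduction of a bis-nitrile (a saturated arm and an E-enenitrile arm).
- The key disconnection is the C*–C5(ImB) bond. It is made by visible-light photoredox addition of a heteroaryl σ-radical (from the 3-iodide) to a Z-γ-amino-enenitrile prepared from (R)-Garner's aldehyde (D-serine series).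
- Ring order: the pyrroles, the ImB core and the oxazolidine are bought preformed. ImA is the only ring built (step 9), and ImB is revealed in step 10.

Assumption: compound 4 is treated as a catalogue building block (if not, it is one NaBH4 reduction from the catalogue 2-carbaldehyde, +1 step). C* denotes the single stereocentre of the target, which is (S) by CIP analysis of the given SMILES.

**Step 1**
Reactants: 1, (R)-Garner's aldehyde, tert-butyl (4R)-4-formyl-2,2-dimethyl-1,3-oxazolidine-3-carboxylate; 2, (trimethylsilyl)acetonitrile
Product: 3, tert-butyl (4S)-4-[(Z)-2-cyanoethenyl]-2,2-dimethyl-1,3-oxazolidine-3-carboxylate (same spatial arrangement as 1; only the CIP descriptor changes)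
Conditions: 2, n-BuLi, B(OiPr)3, THF, −78 °C; then 1, −78 °C → rt; SiO2 (minor E isomer removed)
Reagents that add atoms: (trimethylsilyl)acetonitrile, C[Si](C)(C)CC#N (supplies =CH–C≡N)
Why: Peterson olefination, in which fast addition of the weakly basic α-silyl nitrile anion at −78 °C avoids epimerising 1 and syn-elimination of silanolate favours the Z-enenitrile.

**Step 2**
Reactants: 4, (imidazo[1,2-a]pyrimidin-2-yl)methanol; 5, N-iodosuccinimide
Product: 6, (3-iodoimidazo[1,2-a]pyrimidin-2-yl)methanol
Conditions: NIS, MeCN, 0 °C → rt, dark
Reagents that add atoms: N-iodosuccinimide, O=C1CCC(=O)N1I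
Why: Electrophilic aromatic iodination at C3, the only strongly nucleophilic (enamine-like) ring position; the primary alcohol is inert.

**Step 3 (key step)**
Reactants: 3, Z-enenitrile (2.5 equiv, excess recovered); 6, heteroaryl iodide
Product: 7, tert-butyl (4S)-4-{(1S)-2-cyano-1-[2-(hydroxymethyl)imidazo[1,2-a]pyrimidin-3-yl]ethyl}-2,2-dimethyl-1,3-oxazolidine-3-carboxylate
Conditions: fac-Ir(ppy)3 (1 mol %), Hantzsch ester (1.5 equiv), 2,6-lutidine, degassed DMSO/H2O 9:1, 450 nm LEDs, 25 °C; SiO2 (minor C* epimer removed)
Reagents that add atoms: none beyond reactants 3 and 6 (the Hantzsch ester supplies H only)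
Why: Proposed new method: electron transfer from photoexcited Ir(ppy)3 cleaves the C–I bond of 6 to give the imidazo[1,2-a]pyrimidin-3-yl σ-radical, which adds through an early, sterically tolerant transition state to the β-carbon of 3 (giving the nitrile-stabilised radical, quenched by H-atom transfer from the Hantzsch ester); the Z geometry imposes A(1,3) strain that holds the oxazolidine C4–H in the alkene plane, so the N-Boc/CMe2 wall covers one π-face and the radical enters anti to the C–N bond, setting C* as (S) (anti adduct), and removing the minor epimer here fixes the final ee; the closest known reaction type is photoredox reductive conjugate addition (Giese-type hydroarylation) of halopyridine-derived radicals to simple Michael acceptors, and neither this azole radical nor 1,2-induction from a γ-amino stereocentre has been shown.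

**Step 4**
Reactants: 7; 8, diethyl cyanomethylphosphonate
Product: 9, tert-butyl (4S)-4-{(1S)-2-cyano-1-[2-((E)-2-cyanoethenyl)imidazo[1,2-a]pyrimidin-3-yl]ethyl}-2,2-dimethyl-1,3-oxazolidine-3-carboxylate
Conditions: MnO2 (10 equiv), 8, LiOH, 4 Å MS, THF, 65 °C
Reagents that add atoms: diethyl cyanomethylphosphonate, CCOP(=O)(CC#N)OCC (supplies =CH–C≡N)
Why: Tandem MnO2 oxidation/Horner–Wadsworth–Emmons reaction, in which the heteroaryl carbinol is oxidised selectively and the aldehyde is trapped in situ as the E-enenitrile; LiOH is too weak to deprotonate C*–H or the saturated nitrile.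

**Step 5**
Reactants: 9
Product: 10, tert-butyl (4S)-4-{(1S)-3-amino-1-[2-((E)-3-aminoprop-1-enyl)imidazo[1,2-a]pyrimidin-3-yl]propyl}-2,2-dimethyl-1,3-oxazolidine-3-carboxylate
Conditions: DIBAL-H (6 equiv), CH2Cl2, −78 °C; then MeOH, NaBH4, −78 → 0 °C; Rochelle salt work-up
Reagents that add atoms: none
Why: Two-directional nitrile reduction, where DIBAL adds once and 1,2 to each nitrile (so the E-alkene survives) and borohydride reduces both N-metallo imines in situ; Boc, the N,O-acetal and C* are untouched at −78 °C.

**Step 6**
Reactants: 10; 11, 2,2,2-trichloro-1-(4,5-dibromo-1H-pyrrol-2-yl)ethan-1-one (2.2 equiv)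
Product: 12, the bis(4,5-dibromopyrrole-2-carboxamide) of 10, with the N-Boc oxazolidine retained, (4S,1S)
Conditions: 11, i-Pr2NEt, DMF, rt
Reagents that add atoms: 2,2,2-trichloro-1-(4,5-dibromo-1H-pyrrol-2-yl)ethanone, O=C(c1cc(Br)c(Br)[nH]1)C(Cl)(Cl)Cl (supplies two acyl groups)
Why: Haloform-type acyl transfer with CCl3⁻ as leaving group, acylating only the two primary amines because the third nitrogen is still locked in the N-Boc oxazolidine.

**Step 7**
Reactants: 12
Product: 13, tert-butyl [(2S,3S)-5-(4,5-dibromopyrrole-2-carboxamido)-3-{2-[(E)-3-(4,5-dibromopyrrole-2-carboxamido)prop-1-enyl]imidazo[1,2-a]pyrimidin-3-yl}-1-hydroxypentan-2-yl]carbamate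
Conditions: p-TsOH·H2O (1.5 equiv), MeOH, rt
Reagents that add atoms: none
Why: Acid-catalysed methanolysis of the N,O-acetonide, which is much faster than Boc cleavage; the extra acid only protonates the heterocycle.

**Step 8**
Reactants: 13
Product: 14, the corresponding (2S,3S) N-Boc α-amino aldehyde (1-oxopentan-2-yl carbamate)
Conditions: SO3·pyridine, Et3N, DMSO/CH2Cl2, 0 °C → rt
Reagents that add atoms: none
Why: Parikh–Doering oxidation, in a medium that dissolves this polar substrate; epimerisation α to the aldehyde does not matter because that carbon becomes sp2 in step 9, and C* is β and non-acidic.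

**Step 9**
Reactants: 14; 15, cyanamide
Product: 16, (S)-N-{3-(2-amino-1H-imidazol-4-yl)-3-[2-((E)-3-(4,5-dibromopyrrole-2-carboxamido)prop-1-enyl)imidazo[1,2-a]pyrimidin-3-yl]propyl}-4,5-dibromo-1H-pyrrole-2-carboxamide
Conditions: TFA/CH2Cl2, 0 °C, concentrate; then NH2CN (10 equiv), EtOH/H2O, pH 4.5 (NaOAc/AcOH), 75 °C
Reagents that add atoms: cyanamide, N#CN (supplies C2 and two N of ImA)
Why: Boc removal followed by the α-amino aldehyde/cyanamide 2-aminoimidazole synthesis, in which the guanidine formed on the amine closes on the aldehyde (or on its cyclic N-acyl hemiaminal form) and dehydrates to the aromatic ring, erasing the serine-derived stereocentre and leaving C* as the only one.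

**Step 10**
Reactants: 16
Product: 17, the target, (S)-configured
Conditions: N2H4·H2O (20 equiv), EtOH, 80 °C, Ar; reverse-phase purification, neutralise
Reagents that add atoms: none (hydrazine leaves as pyrazole)
Why: Hydrazinolysis of the fused pyrimidine ring, where hydrazine attacks C5/C7, excises C5–C7 as pyrazole, and leaves N8 as the exocyclic NH2 and N4 as ring NH; the amides, C–Br bonds and (under argon, so no diimide forms) the E-alkene survive.

**Compound list**
1 | (R)-Garner's aldehyde | CC1(C)OC[C@H](C=O)N1C(=O)OC(C)(C)C | starting material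
2 | (trimethylsilyl)acetonitrile | C[Si](C)(C)CC#N | starting material
3 | (4S)-Z-enenitrile oxazolidine | CC1(C)OC[C@H](/C=C\C#N)N1C(=O)OC(C)(C)C | intermediate
4 | (imidazo[1,2-a]pyrimidin-2-yl)methanol | OCc1cn2cccnc2n1 | starting material
5 | N-iodosuccinimide | O=C1CCC(=O)N1I | starting material
6 | (3-iodoimidazo[1,2-a]pyrimidin-2-yl)methanol | OCc1nc2ncccn2c1I | intermediate
7 | photoredox adduct (4S,1S) | CC1(C)OC[C@H]([C@H](CC#N)c2c(CO)nc3ncccn23)N1C(=O)OC(C)(C)C | intermediate
8 | diethyl cyanomethylphosphonate | CCOP(=O)(CC#N)OCC | starting material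
9 | bis-nitrile | CC1(C)OC[C@H]([C@H](CC#N)c2c(/C=C/C#N)nc3ncccn23)N1C(=O)OC(C)(C)C | intermediate
10 | diamine | CC1(C)OC[C@H]([C@H](CCN)c2c(/C=C/CN)nc3ncccn23)N1C(=O)OC(C)(C)C | intermediate
11 | 4,5-dibromo-2-(trichloroacetyl)pyrrole | O=C(c1cc(Br)c(Br)[nH]1)C(Cl)(Cl)Cl | starting material
12 | bis-amide oxazolidine | CC1(C)OC[C@H]([C@H](CCNC(=O)c2cc(Br)c(Br)[nH]2)c2c(/C=C/CNC(=O)c3cc(Br)c(Br)[nH]3)nc3ncccn23)N1C(=O)OC(C)(C)C | intermediate
13 | N-Boc amino alcohol (2S,3S) | OC[C@@H](NC(=O)OC(C)(C)C)[C@H](CCNC(=O)c1cc(Br)c(Br)[nH]1)c1c(/C=C/CNC(=O)c2cc(Br)c(Br)[nH]2)nc2ncccn12 | intermediate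
14 | N-Boc amino aldehyde (2S,3S) | O=C[C@@H](NC(=O)OC(C)(C)C)[C@H](CCNC(=O)c1cc(Br)c(Br)[nH]1)c1c(/C=C/CNC(=O)c2cc(Br)c(Br)[nH]2)nc2ncccn12 | intermediate
15 | cyanamide | N#CN | starting material
16 | ImA-formed, ImB-masked intermediate (S) | Nc1ncc([C@H](CCNC(=O)c2cc(Br)c(Br)[nH]2)c2c(/C=C/CNC(=O)c3cc(Br)c(Br)[nH]3)nc3ncccn23)[nH]1 | intermediate
17 | CID11411715 (S) | Nc1ncc([C@H](CCNC(=O)c2cc(Br)c(Br)[nH]2)c2[nH]c(N)nc2/C=C/CNC(=O)c2cc(Br)c(Br)[nH]2)[nH]1 | target

**Totals:** 10 steps in all; longest linear sequence 9 steps (1 → 3 → 4 → … → 10).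

**Steps most likely to fail**
1. **Step 3 (proposed new step).**
   - Risks: premature H-abstraction by the σ-radical, attack at the less hindered α-carbon, or a modest diastereomer ratio.
   - Fallback (known chemistry): silylate the OH of 6, carry out I/Mg exchange (i-PrMgCl·LiCl), and perform a TMSCl-promoted organocuprate 1,4-addition to the Garner-derived (E)-enoate. The serine enantiomer is chosen to match the established sense of that substrate-controlled addition. Converting ester → primary amide → nitrile then rejoins the route at 7.
2. **Step 5 (double nitrile reduction).**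
   - Risks: amine/imine dimerisation, partial 1,4-reduction, or hydride attack on the pyrimidine ring.
   - Fallback: separate the two arms. Reduce the saturated nitrile directly after step 3 and acylate it. Build the right arm by HWE with triethyl phosphonoacetate, DIBAL reduction to the allylic alcohol, and Mitsunobu reaction with phthalimide. The phthalimide is released in the final hydrazine step, and that amine is acylated last.
3. **Step 9 (aminoimidazole formation on a hindered, poorly water-soluble α-amino aldehyde).**
   - Risks: self-condensation of the amino aldehyde, and thermal or acid stress on C*.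
   - Fallback: form the guanidine first. Remove the Boc group of 13 and guanidinylate with N,N′-di-Boc-1H-pyrazole-1-carboxamidine. Oxidise the alcohol so that the protected guanidine closes to the cyclic hemiaminal, then aromatise with TFA at room temperature without aqueous heating.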